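Warming from 25 °C to 40 °C speeds the curve of E but leaves its height near 13.7%, the last spring reading, and I want to know what stops a flask there.

| flask | X | Q | J | Z | temperature | remark | time |
|---|---|---|---|---|---|---|---|
| autumn | 0.050 M | 0.050 M | 0.11 M | 0.60 mM | 40 °C | the very flask that is asked about, followed so far |  |
| spring | 0.050 M | 0.050 M | 0.11 M | 0.60 mM | 25 °C | run made earlier |  |
| flask | 0.050 M | 0.050 M | 0.110 M | 0.60 mM | 40 °C |  | 12 min |

| run | time / min | E / % |
|---|---|---|
| autumn | 0.500 | 5.1 |
| autumn | 1.00 | 6.5 |
| autumn | 2.00 | 9.9 |
| autumn | 4.00 | 12.0 |
| autumn | 8.00 | 13.3 |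
| spring | 1.00 | 4.1 |
| spring | 2.00 | 6.4 |
| spring | 4.00 | 9.5 |
| spring | 8.00 | 11.9 |
| spring | 15.0 | 13.7 |

(readings scatter by 0.5 percentage points)

- J is single-handed; X and Q are mirror images of each other, charged as a racemate, each of them at the stated concentration
- what is taken out of E is counted as made
- the analysis behind the earlier runs scatters by 0.5 percentage points, standard deviation
- additions bring no volume worth counting
- the handed part of J does not stay in what it makes, so the products of the two hands are mirror images too

- Sunday's: at 12 min add Z, 100% of the amount charged, then wait 4.0 min
- Monday's: at 12 min add J, 50.0% of the amount charged, then wait 4.0 min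
- Thursday's: at 12 min raise the temperature by 25 K, then wait 4.0 min
- Friday's: at 12 min take out 90% of the E then present, then wait 4.0 min
- Tuesday's: change nothing and wait 4.0 min more

- E, in percent of the X and Q together first charged, at 12 min
- the option that brings most further E ("none" if no option brings more than 2 percentage points) (Sunday's / Monday's / Thursday's / Friday's / Tuesday's / none)
- E present, with what was taken out counted in, in percent of the X and Q together first charged, after Monday's
- E present, with what was taken out counted in, in percent of the X and Q together first charged, after Tuesday's

My first estimate is a plain first-order stop, such as a dying catalyst: in the autumn run the gap to that height shrinks between 2.00 min and 4.00 min at 0.402 min⁻¹. But such a curve gives 2.49% at 0.500 min, where the autumn reading is 5.1% with a scatter of 0.5 percentage points, so the autumn start is too fast for it. A supply that falls fastest while it is high fits better, so I suppose that J also consumes itself, two at a time. Let j be the fraction of J still present: it falls at a·j plus a·r·j squared, with r the burn ratio, J spent on itself over J spent on substrate at the start, which I set by hand, to meet the early autumn readings, at 6.00. This rate integrates in closed form, and E becomes S times the logarithm of one plus r·u, with u the finished part, one minus exp(−a·t), and S the height over ln(one plus r), here 7 points. The autumn curve then passes 5.20% at 0.500 min against 5.1% read, but 7.70% at 1.00 min against 6.5%, so this fitted rule is a rough one.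

So I expect 13.7% at 12 min in the asked flask, and waiting should change little. Fresh Z has no place in this rule, and I cannot reckon Friday's from these readings. The objection to a new dose of J is that X is no longer at its charge: if E is its measure, 72.6% remains, and S and a shrink by that share while r grows by it. By this reckoning Monday's brings 6.9 points in 4.0 min, reaching 20.6%, so I commit to Monday's.

The forecast differs from me in the option: it gives 13.8%, names Sunday's, and puts Monday's at 14% and Tuesday's at 13.9%, on the ground of “a fixed catalyst life of about 25 turnovers”.

The flask gives 12.9% at 12 min, with J, the limiting reagent, at 1.9% of its charge. Monday's adds 6.4 points, reaching 19.3%, Sunday's adds 0.032 points, and Tuesday's stands at 12.9%.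

    2 J → L (k = 0.120 L mol⁻¹ s⁻¹, Ea = 60.0 kJ mol⁻¹)
    J + X → E (k = 0.0440 L mol⁻¹ s⁻¹, Ea = 55.0 kJ mol⁻¹)
    Z → D (k = 6.10 × 10⁻⁶ s⁻¹, Ea = 105 kJ mol⁻¹)
    J + Q → G (k = 0.0140 L mol⁻¹ s⁻¹, Ea = 66.0 kJ mol⁻¹)
    E ⇌ G (k = 0.00210 s⁻¹, Ea = 99.0 kJ mol⁻¹)
    X + Z ⇌ Q + Z, rate k6*[Z]*[X] forward; the back reaction follows from the equilibrium constant (k = 280 L mol⁻¹ s⁻¹, Ea = 35.0 kJ mol⁻¹)
    (constants at 40 °C)

The neighbouring flask is charged with 0.44 M of J and is otherwise the same, so its burn ratio grows with the charge to 24.0, and the same logarithm gives 22.6% at 12 min. That neighbouring flask gives 18.9%, with 64% of its X and 0.59% of its J left.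

The data were computed from invented constants, noise included.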